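## The problem

Honyucitrin 23 is a flavone in which a 5,7-dihydroxylated benzo ring A is fused across C4a–C8a to a 4-pyranone (ring C) that carries at C2 a 4-hydroxyphenyl ring B with prenyl groups at C3' and C5'. The molecule has no stereocentre, so the task is one of regiochemistry and functional-group tolerance only: ring A needs oxygen at C5 and C7 with hydrogen at C6 and C8, and ring B needs two C-prenyl groups flanking the 4'-oxygen. The prenyl alkenes are the fragile part: next to a free 4'-OH they close to chromans under acid, they are reduced under hydrogenolysis, and they react with electrophilic oxidants, so the late steps must avoid strong acid, hydrogen and oxidants. The pyranone intermediates are opened by hydroxide and by amines at the ring carbons next to O1. The feature that makes the key step possible is that ring A is a resorcinol-type ring fused across the C4a–C8a bond, with the C5 oxygen peri to the C4 carbonyl, which is the pattern formed when a vinylketene whose vinyl arm is C8a=C4a combines with an oxygen-substituted alkyne. In a 2-aryl-4-pyranone that C=C bond is an enol-ether double bond with little aromatic character, so ring A can be grown onto a monocyclic pyranone, and its two oxygens arrive already differentiated.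

## Retrosynthesis

23 from 22. The two O–Si bonds at C7–O and C4'–O are cut. Silyl ethers are chosen over acetals or benzyl ethers because fluoride removes them without acid or hydrogen, which the prenyl groups would not tolerate. The precursor 22 differs from the target only by two protecting groups, and the forward step only has to keep the medium from becoming strongly basic.

22 from 13 and 18. Four ring-A bonds are cut: C8–C8a, C7–C8, C5–C6 and C4a–C5. This removes ring A completely and leads to the monocyclic pyranonyl diazomethyl ketone 13 and the two-carbon ynol silyl ether 18. Cuts through ring C would keep a preformed phloroglucinol ring and force its three oxygens to be protected or differentiated. Here the C5 hydroxyl comes from the ketene oxygen and the C7 oxygen from the alkyne, so ring A never carries a protecting group that has to be put on. The forward reaction has to excite the diazo group selectively, orient the ketene and the alkyne correctly, and close the new ring onto C4a.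

18 from 14 and 15. The O–Si bond and the C–O bond of the ynol ether are cut, leading to acetylene 14, a peroxide oxygen donor and the silyl triflate 15. The forward step must oxidise a monolithium acetylide to the ynolate and silylate it on oxygen.

13 from 11. The bond between the carbonyl carbon and the diazo carbon is cut. The diazo carbon becomes C8 and the carboxyl carbon becomes C5. The acid 11 is activated as the mixed anhydride 12 so that no hydrogen chloride is generated near the prenyl groups. The forward step asks for acylation of the C1 diazo reagent in preference to its cycloaddition to the pyranone.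

11 from 10 from 9. Ester hydrolysis is followed backwards by opening of the O1 bridge (one C–O bond), which gives the open-chain 2,4,6-triketo ester 9. Either flanking carbonyl can supply O1 and both lead to the same pyranone, so there is no regiochemical issue. The forward ring closure has to be a mild dehydration.

9 from 7 and 8. The C4a–C8a bond is cut. Diethyl oxalate 8 supplies C8a and the future C5, and the diketone 7 supplies the rest of the chain. The forward step needs acylation at the terminal methyl group of 7, which its dianion provides.

7 from 5 and 6. The C3–C4 bond is cut. The acetyl donor 6 supplies C4 and C4a, and the aryl methyl ketone 5 supplies C2, C3 and ring B. A mild, alkoxide-free C-acylation is required because 5 carries an aryl silyl ether.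

5 from 3 and 4, and 3 from 1 and 2. The O–Si bond and then the two aryl–prenyl bonds are cut, leading to 4-hydroxyacetophenone 1, prenyl bromide 2 and chlorotriisopropylsilane 4. The para acetyl group blocks the only other reactive ring position, so C-alkylation of the phenoxide can occur only at C3' and C5'.

## Roads not taken

Alternative 1: Ring B is built last by a (3+3) benzannulation. The cut goes through C2'–C3' and C5'–C6'. The symmetrical ketone 2,10-dimethylundeca-2,9-dien-6-one A2 would supply C3', C4' and C5' with the phenol oxygen and both prenyl chains. The vinamidinium salt 2-[5,7-bis(tosyloxy)-4-oxo-4H-chromen-2-yl]-1,3-bis(dimethylamino)trimethinium hexafluorophosphate A3 would supply C2', C1' and C6'. In the forward step the enolate of A2 condenses twice with A3, both amino groups leave, and 5,7-bis(tosyloxy)-4'-hydroxy-3',5'-diprenylflavone A1 results. Detosylation of A1 would finish the synthesis.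
- Merit: both prenyl groups are placed by construction, with no phenol C-alkylation. In this respect the road is better than the chosen route, whose step 1 is its least selective reaction.
- Weak points: the condensation needs a strong alkoxide base and liberates a secondary amine, and both open a 2-substituted chromone at C2. The aryl sulfonates on ring A are base-labile. A3 has to be made by Vilsmeier-type chemistry on a chromone that already carries protected ring A. Removing two aryl tosylates from A1 at the end again exposes the chromone to nucleophilic base.
- Comparison: against the prenyl regiocontrol of this road, the chosen plan sets a key step that runs without base, a ring A that needs no protecting groups, and a fluoride-only endgame.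

Alternative 2: Ring C is assembled in one palladium-catalysed three-component step. The cut removes C4a–C4, C4–C3 and O1–C2. 2-Iodo-3,5-bis(methoxymethoxy)phenol A5, carbon monoxide A7 and the arylalkyne 5-ethynyl-2-(methoxymethoxy)-1,3-bis(3-methylbut-2-en-1-yl)benzene A6 would be joined by carbonylative coupling and cyclisation to 5,7,4'-tris(methoxymethoxy)-3',5'-diprenylflavone A4.
- Merit: this is the most convergent road, and the ring-forming reaction has broader precedent on flavones than the chosen key step.
- Weak points: closure of the intermediate ynone can go 5-exo to the aurone skeleton instead of 6-endo. A5 requires a desymmetrised, doubly protected iodophloroglucinol. A6 still has to come from a diprenylated phenol, so the prenylation problem remains. The three acetals of A4 must finally be removed with acid, exactly where the freed 4'-OH sits between two prenyl groups and can close to a chroman.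
- Comparison: this road is shorter in the longest linear sequence and safer in its key step. The chosen plan sets against it an endgame without acid and a ring A whose oxygens are created in differentiated form and never protected.

Alternative 3: Ring C is closed by a thermal Mentzer annulation. The cut removes C4a–C4 and O1–C2. Phloroglucinol A9 and the aroylacetate ethyl 3-[4-(tert-butyldimethylsilyloxy)-3,5-bis(3-methylbut-2-en-1-yl)phenyl]-3-oxopropanoate A10 would be heated together without solvent or catalyst to give 4'-(tert-butyldimethylsilyloxy)-5,7-dihydroxy-3',5'-diprenylflavone A8. Fluoride would then convert A8 into 23.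
- Merit: this is clearly the shortest road. A9 is symmetrical, so there is no regiochemical question and no ring-A protection. In step count it is better than the chosen plan by a wide margin.
- Weak points: the melt of the triphenol A9 above 200 °C can take over the silyl group from the 4'-oxygen of A10 and can then cyclise the prenyl groups onto the freed phenol. Pechmann-type closure to the 4-arylcoumarin competes. The efficiency of such melts is typically modest.
- Comparison: the chosen plan sets against it that none of its steps is heated above 80 °C and that the prenyl groups never meet a hot phenolic medium. If only 23 is wanted, this road is the pragmatic one, and it is kept as the fallback for the key step.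

Key step: step 9

Remark on the chemistry: (triisopropylsilyloxy)ethyne 18 is assumed not to be a stock chemical and is prepared in step 8; diazomethane is used as a freshly prepared ethereal solution; flavone numbering (O1, C2 to C8a, primed numbers for ring B) is used for all pyranone intermediates.

## Route

Step 1
Reactants: 1 4-hydroxyacetophenone; 2 prenyl bromide (1-bromo-3-methylbut-2-ene)
Product: 3 1-[4-hydroxy-3,5-bis(3-methylbut-2-en-1-yl)phenyl]ethan-1-one
Conditions: 2 (2.5 equiv), KOH (10% aq), 0 °C to rt; mono-prenylated phenol resubmitted
Reagents that add atoms: none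
Why: Phenoxide C-alkylation (ortho-prenylation): in water the phenoxide oxygen is hydrogen-bonded, so the allylic bromide is attacked in part by the ring carbons, and with the para position blocked by the acetyl group only C3 and C5 can react. The O-prenyl ether and the mono-prenyl phenol are expected by-products; the latter is recycled, and modest efficiency is accepted in a first step on cheap materials.

Step 2
Reactants: 3 1-[4-hydroxy-3,5-bis(3-methylbut-2-en-1-yl)phenyl]ethan-1-one; 4 chlorotriisopropylsilane
Product: 5 1-[3,5-bis(3-methylbut-2-en-1-yl)-4-(triisopropylsilyloxy)phenyl]ethan-1-one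
Conditions: imidazole, DMAP (cat.), DMF, 50 °C
Reagents that add atoms: none
Why: O-Silylation of a phenol; the para acetyl group makes the phenoxide easy to form and mild heating overcomes the two ortho substituents. The silyl ether blocks chroman formation and ketene trapping later, is shielded against bases by its ortho neighbours, and leaves with fluoride together with the C7 silyl ether at the end.

Step 3
Reactants: 5 1-[3,5-bis(3-methylbut-2-en-1-yl)-4-(triisopropylsilyloxy)phenyl]ethan-1-one; 6 1-acetyl-1H-benzotriazole
Product: 7 1-[3,5-bis(3-methylbut-2-en-1-yl)-4-(triisopropylsilyloxy)phenyl]butane-1,3-dione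
Conditions: MgBr2·OEt2, i-Pr2NEt, CH2Cl2, rt
Reagents that add atoms: none
Why: Crossed Claisen-type C-acylation under soft enolisation: MgBr2 activates the ketone so that the amine can enolise it, and the magnesium enolate is acetylated on carbon by the N-acylbenzotriazole. The product is held as a magnesium diketonate, which prevents a second acylation, and no alkoxide is present to attack the aryl silyl ether.

Step 4
Reactants: 7 1-[3,5-bis(3-methylbut-2-en-1-yl)-4-(triisopropylsilyloxy)phenyl]butane-1,3-dione; 8 diethyl oxalate
Product: 9 ethyl 6-[3,5-bis(3-methylbut-2-en-1-yl)-4-(triisopropylsilyloxy)phenyl]-2,4,6-trioxohexanoate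
Conditions: LiN(i-Pr)2 (2.2 equiv), THF, −78 to 0 °C; then added to 8 (2 equiv), THF, −78 °C; 1 M HCl, 0 °C
Reagents that add atoms: none
Why: Acylation of a 1,3-diketone dianion (Claisen condensation at the terminal methyl group): the second deprotonation gives the more reactive terminal carbanion, which attacks the oxalate and forms the future C4a–C8a bond. Inverse addition to excess oxalate at −78 °C keeps the tetrahedral adduct intact until the quench and suppresses double addition.

Step 5
Reactants: 9 ethyl 6-[3,5-bis(3-methylbut-2-en-1-yl)-4-(triisopropylsilyloxy)phenyl]-2,4,6-trioxohexanoate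
Product: 10 ethyl 6-[3,5-bis(3-methylbut-2-en-1-yl)-4-(triisopropylsilyloxy)phenyl]-4-oxo-4H-pyran-2-carboxylate
Conditions: TsOH·H2O (5 mol %), toluene, 4 Å MS, 50 °C
Reagents that add atoms: none
Why: Acid-catalysed cyclodehydration of a 1,3,5-triketone to a 4-pyranone: the enol oxygen at the aryl ketone adds to the very electrophilic 2-oxo ester carbonyl (6-exo-trig) and the hemiketal loses water, closing the O1 bridge. Only catalytic sulfonic acid at 50 °C is used and the phenol is silylated, so the prenyl groups have no internal nucleophile to cyclise onto.

Step 6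
Reactants: 10 ethyl 6-[3,5-bis(3-methylbut-2-en-1-yl)-4-(triisopropylsilyloxy)phenyl]-4-oxo-4H-pyran-2-carboxylate
Product: 11 6-[3,5-bis(3-methylbut-2-en-1-yl)-4-(triisopropylsilyloxy)phenyl]-4-oxo-4H-pyran-2-carboxylic acid
Conditions: LiOH·H2O (1.1 equiv), THF/H2O, 0 °C; then 1 M HCl to pH 3, 0 °C
Reagents that add atoms: lithium hydroxide, [Li+].[OH-]
Why: Saponification of an ester activated by the α-oxygen and the vinylogous carbonyl; one equivalent of hydroxide at 0 °C should hydrolyse it faster than hydroxide adds to the pyranone ring or attacks the shielded aryl silyl ether. Brief cold acidification should leave the prenyl groups untouched.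

Step 7
Reactants: 11 6-[3,5-bis(3-methylbut-2-en-1-yl)-4-(triisopropylsilyloxy)phenyl]-4-oxo-4H-pyran-2-carboxylic acid
Product: 13 2-(2-diazoacetyl)-6-[3,5-bis(3-methylbut-2-en-1-yl)-4-(triisopropylsilyloxy)phenyl]-4H-pyran-4-one, via isobutyl carbonic anhydride 12 (not isolated)
Conditions: i-BuOCOCl, N-methylmorpholine, THF, −15 °C; then CH2N2 (Et2O), −15 to 0 °C
Reagents that add atoms: diazomethane, C=[N+]=[N-]; isobutyl chloroformate, CC(C)COC(Cl)=O
Why: Acylation of diazomethane by a mixed carbonic anhydride (the first stage of an Arndt–Eistert sequence): the anhydride forms without free hydrogen chloride, and diazomethane attacks the more electrophilic acyl carbonyl to give the diazomethyl ketone. At or below 0 °C acylation should be much faster than dipolar cycloaddition of diazomethane to the pyranone double bonds.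

Step 8
Reactants: 14 acetylene; 15 triisopropylsilyl trifluoromethanesulfonate
Product: 18 (triisopropylsilyloxy)ethyne, via lithium acetylide 16 (not isolated), via lithium ethynolate 17 (not isolated)
Conditions: 14 (excess), n-BuLi, THF, −78 °C; t-BuOOLi (from t-BuOOH and LiN(SiMe3)2), THF, −78 to −40 °C; 15, −78 to 0 °C
Reagents that add atoms: tert-butyl hydroperoxide, CC(C)(C)OO; n-butyllithium, [Li]CCCC
Why: Oxenoid oxygen transfer from lithium tert-butyl peroxide to a lithium acetylide gives the ynolate, the usual entry to 1-silyloxyalkynes from terminal alkynes, and the hard, bulky silyl triflate should silylate the ynolate on oxygen. Triisopropylsilyl ynol ethers are the isolable, distillable members of this class. The monolithium acetylide is kept cold because it disproportionates on warming.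

Step 9
Reactants: 13 2-(2-diazoacetyl)-6-[3,5-bis(3-methylbut-2-en-1-yl)-4-(triisopropylsilyloxy)phenyl]-4H-pyran-4-one; 18 (triisopropylsilyloxy)ethyne
Product: 22 5-hydroxy-7,4'-bis(triisopropylsilyloxy)-3',5'-diprenylflavone, via pyranonylketene 19 (not isolated), via silyloxycyclobutenone 20 (not isolated), via dienylketene 21 (not isolated)
Conditions: 18 (3 equiv), ClCH2CH2Cl (0.02 M), hν (LED, ca. 440 nm), 20 °C; then 80 °C
Reagents that add atoms: none
Why: Excitation of the weak visible n–π* band of the diazoketone expels N2 and triggers the Wolff rearrangement, in which the pyranonyl group migrates from the carbonyl carbon to the diazo carbon (C8–C8a) to give ketene 19. The electrophilic central carbon of 19 is attacked by the nucleophilic CH terminus of the ynol silyl ether and the ketene α-carbon bonds to the oxygen-bearing alkyne carbon, so the (2+2) cycloaddition forms C5–C6 and C7–C8 and gives cyclobutenone 20 with the silyloxy group on the future C7. At 80 °C 20 opens reversibly by thermal conrotatory 4π cleavage to dienylketene 21; only the isomer with the ketene arm cis to the pyranone can react on, and its consumption drains the equilibrium. Ring A then closes by thermal disrotatory 6π electrocyclisation of the ketene carbon onto C4a, the only carbon neighbour of C8a (the other neighbour is O1), and the resulting cyclohexadienone, a β-diketone with an acidic C4a–H, tautomerises to the phenol. The closest known reaction type is the photochemical second-generation Danheiser benzannulation of aryl and heteroaryl diazomethyl ketones with triisopropylsilyloxyalkynes, applied here to a 4-pyranon-2-yl diazoketone whose C8a=C4a bond is an enol-ether double bond with little aromatic stabilisation to lose. No stereocentre survives: the single sp3 carbon of 20 is formed racemic and is flattened on ring opening. The step needs regioselectivity in the (2+2) event, secured by the strong polarisation of the siloxyalkyne; chemoselective excitation, secured by irradiating near 440 nm where the pyranone, the prenyl alkenes and the flavone product should not absorb appreciably; and protection of the product against O-acylation by 19, secured by the hydrogen bond from the new C5–OH to the C4 carbonyl and by the excess of 18.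

Step 10
Reactants: 22 5-hydroxy-7,4'-bis(triisopropylsilyloxy)-3',5'-diprenylflavone
Product: 23 honyucitrin (5,7,4'-trihydroxy-3',5'-diprenylflavone)
Conditions: Bu4NF (2.5 equiv), AcOH (2.5 equiv), THF, 0 °C to rt
Reagents that add atoms: none
Why: Fluoride cleavage of two aryl silyl ethers in one operation; acetic acid buffers the phenoxides so that the pyranone ring is not exposed to strong base, and no strong acid, reductant or oxidant touches the prenyl groups.

## Compound list

1 | 4-hydroxyacetophenone | CC(=O)c1ccc(O)cc1 | starting material
2 | prenyl bromide (1-bromo-3-methylbut-2-ene) | CC(C)=CCBr | starting material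
3 | 1-[4-hydroxy-3,5-bis(3-methylbut-2-en-1-yl)phenyl]ethan-1-one | CC(=O)c1cc(CC=C(C)C)c(O)c(CC=C(C)C)c1 | intermediate
4 | chlorotriisopropylsilane | CC(C)[Si](Cl)(C(C)C)C(C)C | starting material
5 | 1-[3,5-bis(3-methylbut-2-en-1-yl)-4-(triisopropylsilyloxy)phenyl]ethan-1-one | CC(=O)c1cc(CC=C(C)C)c(O[Si](C(C)C)(C(C)C)C(C)C)c(CC=C(C)C)c1 | intermediate
6 | 1-acetyl-1H-benzotriazole | CC(=O)n1nnc2ccccc12 | starting material
7 | 1-[3,5-bis(3-methylbut-2-en-1-yl)-4-(triisopropylsilyloxy)phenyl]butane-1,3-dione | CC(=O)CC(=O)c1cc(CC=C(C)C)c(O[Si](C(C)C)(C(C)C)C(C)C)c(CC=C(C)C)c1 | intermediate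
8 | diethyl oxalate | CCOC(=O)C(=O)OCC | starting material
9 | ethyl 6-[3,5-bis(3-methylbut-2-en-1-yl)-4-(triisopropylsilyloxy)phenyl]-2,4,6-trioxohexanoate | CCOC(=O)C(=O)CC(=O)CC(=O)c1cc(CC=C(C)C)c(O[Si](C(C)C)(C(C)C)C(C)C)c(CC=C(C)C)c1 | intermediate
10 | ethyl 6-[3,5-bis(3-methylbut-2-en-1-yl)-4-(triisopropylsilyloxy)phenyl]-4-oxo-4H-pyran-2-carboxylate | CCOC(=O)c1cc(=O)cc(-c2cc(CC=C(C)C)c(O[Si](C(C)C)(C(C)C)C(C)C)c(CC=C(C)C)c2)o1 | intermediate
11 | 6-[3,5-bis(3-methylbut-2-en-1-yl)-4-(triisopropylsilyloxy)phenyl]-4-oxo-4H-pyran-2-carboxylic acid | OC(=O)c1cc(=O)cc(-c2cc(CC=C(C)C)c(O[Si](C(C)C)(C(C)C)C(C)C)c(CC=C(C)C)c2)o1 | intermediate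
12 | mixed anhydride of 11 with isobutyl hydrogen carbonate (not isolated) | CC(C)COC(=O)OC(=O)c1cc(=O)cc(-c2cc(CC=C(C)C)c(O[Si](C(C)C)(C(C)C)C(C)C)c(CC=C(C)C)c2)o1 | intermediate
13 | 2-(2-diazoacetyl)-6-[3,5-bis(3-methylbut-2-en-1-yl)-4-(triisopropylsilyloxy)phenyl]-4H-pyran-4-one | [N-]=[N+]=CC(=O)c1cc(=O)cc(-c2cc(CC=C(C)C)c(O[Si](C(C)C)(C(C)C)C(C)C)c(CC=C(C)C)c2)o1 | intermediate
14 | acetylene | C#C | starting material
15 | triisopropylsilyl trifluoromethanesulfonate | CC(C)[Si](OS(=O)(=O)C(F)(F)F)(C(C)C)C(C)C | starting material
16 | lithium acetylide (not isolated) | [Li+].[C-]#C | intermediate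
17 | lithium ethynolate (not isolated) | [Li+].[O-]C#C | intermediate
18 | (triisopropylsilyloxy)ethyne | C#CO[Si](C(C)C)(C(C)C)C(C)C | intermediate
19 | 2-(2-oxoethenyl)-6-[3,5-bis(3-methylbut-2-en-1-yl)-4-(triisopropylsilyloxy)phenyl]-4H-pyran-4-one (ketene, not isolated) | O=C=Cc1cc(=O)cc(-c2cc(CC=C(C)C)c(O[Si](C(C)C)(C(C)C)C(C)C)c(CC=C(C)C)c2)o1 | intermediate
20 | racemic 2-[4-oxo-2-(triisopropylsilyloxy)cyclobut-2-en-1-yl]-6-[3,5-bis(3-methylbut-2-en-1-yl)-4-(triisopropylsilyloxy)phenyl]-4H-pyran-4-one (not isolated) | O=C1C=C(O[Si](C(C)C)(C(C)C)C(C)C)C1c1cc(=O)cc(-c2cc(CC=C(C)C)c(O[Si](C(C)C)(C(C)C)C(C)C)c(CC=C(C)C)c2)o1 | intermediate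
21 | 2-[(1E)-4-oxo-2-(triisopropylsilyloxy)buta-1,3-dien-1-yl]-6-[3,5-bis(3-methylbut-2-en-1-yl)-4-(triisopropylsilyloxy)phenyl]-4H-pyran-4-one (dienylketene with the ketene arm cis to the pyranone, not isolated) | O=C=C/C(O[Si](C(C)C)(C(C)C)C(C)C)=C\c1cc(=O)cc(-c2cc(CC=C(C)C)c(O[Si](C(C)C)(C(C)C)C(C)C)c(CC=C(C)C)c2)o1 | intermediate
22 | 5-hydroxy-7,4'-bis(triisopropylsilyloxy)-3',5'-diprenylflavone | CC(C)=CCc1cc(-c2cc(=O)c3c(O)cc(O[Si](C(C)C)(C(C)C)C(C)C)cc3o2)cc(CC=C(C)C)c1O[Si](C(C)C)(C(C)C)C(C)C | intermediate
23 | honyucitrin (5,7,4'-trihydroxy-3',5'-diprenylflavone) | CC(C)=CCc1cc(-c2cc(=O)c3c(O)cc(O)cc3o2)cc(CC=C(C)C)c1O | target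

## Step count and least certain steps

Total step count: 10. Longest linear sequence: 9 steps (steps 1 to 7, 9 and 10, through compounds 1, 3, 5, 7, 9, 10, 11, 13, 22 and 23); step 8 is a one-step side branch.

Step 9 (key step). The cascade has not been run on a 4-pyranonyl diazoketone. The ketene may be lost to dimerisation or adventitious nucleophiles before it meets the alkyne, light absorption by other chromophores may cause photodegradation if the diazo band is too weak at the chosen wavelength, and the thermal ring opening may stall at the cyclobutenone stage. Fallback: ring C is closed instead, with known chemistry. It sets out from 5. Claisen condensation with diethyl carbonate (NaH, THF, reflux) should give the β-keto ester ethyl 3-[3,5-bis(3-methylbut-2-en-1-yl)-4-(triisopropylsilyloxy)phenyl]-3-oxopropanoate F1. Heating F1 with phloroglucinol A9 without solvent (Mentzer pyrone synthesis) should form C4a–C4 and O1–C2 and give 5,7-dihydroxy-3',5'-diprenyl-4'-(triisopropylsilyloxy)flavone F2. Fluoride treatment of F2 under the conditions of step 10 returns to the route at 23.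

Step 8. The monolithium acetylide may disproportionate before oxygen transfer is complete at the low temperature it requires, and silylation of the unsubstituted ynolate may occur partly on carbon. Fallback: a fluoride-labile alkyl ynol ether is used in place of 18. It sets out from commercial 2-(trimethylsilyl)ethanol and from 13. The potassium alkoxide (KH, THF) with trichloroethylene should give (E)-[2-(1,2-dichloroethenyloxy)ethyl]trimethylsilane F3. Treatment of F3 with n-BuLi at −78 °C and then methanol should give [2-(ethynyloxy)ethyl]trimethylsilane F4. F4 replaces 18 under the conditions of step 9 and should give 5-hydroxy-3',5'-diprenyl-4'-(triisopropylsilyloxy)-7-[2-(trimethylsilyl)ethoxy]flavone F5. CsF in DMF at 60 to 80 °C should cleave both the silyl ether and the 2-(trimethylsilyl)ethyl ether of F5, returning to the route at 23.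

Step 1. Alkylation is unselective: O-alkylation, incomplete second C-alkylation and over-alkylation all compete, so the material throughput may be too low. Fallback: the prenyl groups are introduced by cross-coupling. It sets out from 1. Iodination (I2, KI, aqueous NH3) should give 1-(4-hydroxy-3,5-diiodophenyl)ethan-1-one F6. Double Stille coupling of F6 with tributyl(3-methylbut-2-en-1-yl)stannane (Pd(PPh3)4, DMF, 90 °C) should deliver the linear prenyl groups and return to the route at 3.

Step 5. Acid-mediated isomerisation or hydration of the prenyl double bonds, or loss of the silyl ether, may accompany the dehydration. Fallback: the ring is closed without protic acid by a different mode of activation. It sets out from 9 and returns at 10. PPh3 and CCl4 in THF with Et3N convert one enol oxygen into an oxyphosphonium leaving group (Appel-type activation), so that the other enol oxygen closes the ring by addition–elimination. No new compound lies on the way.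

Step 7. Diazomethane may add as a dipole to the acyl-substituted pyranone double bond, or attack the carbonate carbonyl of the anhydride, instead of being acylated. Fallback: the diazo group is installed by diazo transfer instead of acylation. It sets out from 11. Coupling with N,O-dimethylhydroxylamine hydrochloride through the mixed anhydride 12 should give the Weinreb amide 6-[3,5-bis(3-methylbut-2-en-1-yl)-4-(triisopropylsilyloxy)phenyl]-N-methoxy-N-methyl-4-oxo-4H-pyran-2-carboxamide F7. MeMgBr (THF, −78 °C) should convert F7 into the methyl ketone 2-acetyl-6-[3,5-bis(3-methylbut-2-en-1-yl)-4-(triisopropylsilyloxy)phenyl]-4H-pyran-4-one F8. LiN(SiMe3)2 and 2,2,2-trifluoroethyl trifluoroacetate should convert F8 into 4,4,4-trifluoro-1-{6-[3,5-bis(3-methylbut-2-en-1-yl)-4-(triisopropylsilyloxy)phenyl]-4-oxo-4H-pyran-2-yl}butane-1,3-dione F9, used crude. Treatment of F9 with methanesulfonyl azide, Et3N and water in MeCN (detrifluoroacetylative diazo transfer) returns to the route at 13.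

## Further compounds

F1 | step 9 | ethyl 3-[3,5-bis(3-methylbut-2-en-1-yl)-4-(triisopropylsilyloxy)phenyl]-3-oxopropanoate | CCOC(=O)CC(=O)c1cc(CC=C(C)C)c(O[Si](C(C)C)(C(C)C)C(C)C)c(CC=C(C)C)c1
F2 | step 9 | 5,7-dihydroxy-3',5'-diprenyl-4'-(triisopropylsilyloxy)flavone | CC(C)=CCc1cc(-c2cc(=O)c3c(O)cc(O)cc3o2)cc(CC=C(C)C)c1O[Si](C(C)C)(C(C)C)C(C)C
F3 | step 8 | (E)-[2-(1,2-dichloroethenyloxy)ethyl]trimethylsilane | C[Si](C)(C)CCO/C(Cl)=C\Cl
F4 | step 8 | [2-(ethynyloxy)ethyl]trimethylsilane | C[Si](C)(C)CCOC#C
F5 | step 8 | 5-hydroxy-3',5'-diprenyl-4'-(triisopropylsilyloxy)-7-[2-(trimethylsilyl)ethoxy]flavone | CC(C)=CCc1cc(-c2cc(=O)c3c(O)cc(OCC[Si](C)(C)C)cc3o2)cc(CC=C(C)C)c1O[Si](C(C)C)(C(C)C)C(C)C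
F6 | step 1 | 1-(4-hydroxy-3,5-diiodophenyl)ethan-1-one | CC(=O)c1cc(I)c(O)c(I)c1
F0 | step 5 | none | none
F7 | step 7 | 6-[3,5-bis(3-methylbut-2-en-1-yl)-4-(triisopropylsilyloxy)phenyl]-N-methoxy-N-methyl-4-oxo-4H-pyran-2-carboxamide | CON(C)C(=O)c1cc(=O)cc(-c2cc(CC=C(C)C)c(O[Si](C(C)C)(C(C)C)C(C)C)c(CC=C(C)C)c2)o1
F8 | step 7 | 2-acetyl-6-[3,5-bis(3-methylbut-2-en-1-yl)-4-(triisopropylsilyloxy)phenyl]-4H-pyran-4-one | CC(=O)c1cc(=O)cc(-c2cc(CC=C(C)C)c(O[Si](C(C)C)(C(C)C)C(C)C)c(CC=C(C)C)c2)o1
F9 | step 7 | 4,4,4-trifluoro-1-{6-[3,5-bis(3-methylbut-2-en-1-yl)-4-(triisopropylsilyloxy)phenyl]-4-oxo-4H-pyran-2-yl}butane-1,3-dione | O=C(CC(=O)C(F)(F)F)c1cc(=O)cc(-c2cc(CC=C(C)C)c(O[Si](C(C)C)(C(C)C)C(C)C)c(CC=C(C)C)c2)o1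
A1 | alternative 1 | 5,7-bis(tosyloxy)-4'-hydroxy-3',5'-diprenylflavone | Cc1ccc(cc1)S(=O)(=O)Oc1cc(OS(=O)(=O)c2ccc(C)cc2)c2c(c1)oc(cc2=O)-c1cc(CC=C(C)C)c(O)c(CC=C(C)C)c1
A2 | alternative 1 | 2,10-dimethylundeca-2,9-dien-6-one | CC(C)=CCCC(=O)CCC=C(C)C
A3 | alternative 1 | 2-[5,7-bis(tosyloxy)-4-oxo-4H-chromen-2-yl]-1,3-bis(dimethylamino)trimethinium hexafluorophosphate | C[N+](C)=CC(=CN(C)C)c1cc(=O)c2c(OS(=O)(=O)c3ccc(C)cc3)cc(OS(=O)(=O)c3ccc(C)cc3)cc2o1.F[P-](F)(F)(F)(F)F
A4 | alternative 2 | 5,7,4'-tris(methoxymethoxy)-3',5'-diprenylflavone | COCOc1cc(OCOC)c2c(c1)oc(cc2=O)-c1cc(CC=C(C)C)c(OCOC)c(CC=C(C)C)c1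
A5 | alternative 2 | 2-iodo-3,5-bis(methoxymethoxy)phenol | COCOc1cc(O)c(I)c(OCOC)c1
A6 | alternative 2 | 5-ethynyl-2-(methoxymethoxy)-1,3-bis(3-methylbut-2-en-1-yl)benzene | C#Cc1cc(CC=C(C)C)c(OCOC)c(CC=C(C)C)c1
A7 | alternative 2 | carbon monoxide | [C-]#[O+]
A8 | alternative 3 | 4'-(tert-butyldimethylsilyloxy)-5,7-dihydroxy-3',5'-diprenylflavone | CC(C)=CCc1cc(-c2cc(=O)c3c(O)cc(O)cc3o2)cc(CC=C(C)C)c1O[Si](C)(C)C(C)(C)C
A9 | alternative 3 | phloroglucinol | Oc1cc(O)cc(O)c1
A10 | alternative 3 | ethyl 3-[4-(tert-butyldimethylsilyloxy)-3,5-bis(3-methylbut-2-en-1-yl)phenyl]-3-oxopropanoate | CCOC(=O)CC(=O)c1cc(CC=C(C)C)c(O[Si](C)(C)C(C)(C)C)c(CC=C(C)C)c1
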